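**Plan**
- Retrosynthetic cuts, in order: the three O–Si bonds (global desilylation); the C6–CH2 bond of the two-carbon link (sp2–sp3 Suzuki–Miyaura coupling); the C3=C4 alkene back to a C4 ketone; the pyran ring at C2–C3; last the C2–O1 aryl ether bond and the allylic C–O bond of the side chain.
- The C2–C3 closure is a carbenoid C–H insertion. A rhodium carbenoid on the future C3 (diazomethyl ketone, with the C4 carbonyl as a temporary oxidation level) inserts into the C2–H bond of an open aryl sec-alkyl ether.
- Enabling feature: C2 carries the ring oxygen O1, so its C–H bond in the open ether is α to oxygen and hydridic. O1 (on C8a) and C4 (on C4a) are ortho on the benzo ring, which holds that C–H bond in reach of a six-membered insertion transition state.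
- Forward order: side-chain alcohol → aryl ether → diazoketone → pyranone ring → reduction and dehydration to the 2H-chromene → catechol arm joined at C6 → desilylation.
- Stereochemistry: the only stereocentre comes from (R)-6-methylhept-5-en-2-ol. Mitsunobu etherification inverts it to the (S)-ether, and the insertion replaces H by C3 with retention to give (S)-C2. The (E)-alkene comes from selenium dioxide oxidation of the (E)-methyl group.

Key step: step 5

Remark: (R)-6-methylhept-5-en-2-ol ((R)-sulcatol) is treated as a purchasable chiral-pool alcohol; C2 of the target is (S).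

**Step 1**
Reactants: 1 (R)-6-methylhept-5-en-2-ol
Product: 2 (2E,6R)-2-methylhept-2-ene-1,6-diol
Conditions: SeO2 (cat.), t-BuOOH, salicylic acid (cat.), CH2Cl2, 0 °C to rt
Reagents that add atoms: tert-butyl hydroperoxide CC(C)(C)OO (source of the new oxygen, delivered through selenium dioxide O=[Se]=O)
Why: Catalytic selenium dioxide allylic oxidation (ene reaction, then 2,3-sigmatropic shift) should hydroxylate the (E)-methyl group of the gem-dimethyl alkene and so fix the (E)-allylic alcohol, while the secondary carbinol centre is not touched.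

**Step 2**
Reactants: 2 (2E,6R)-2-methylhept-2-ene-1,6-diol
Product: 3 (2R,5E)-7-[(tert-butyldimethylsilyl)oxy]-6-methylhept-5-en-2-ol
Conditions: TBSCl (1 equiv), imidazole, CH2Cl2, -20 °C to 0 °C
Reagents that add atoms: tert-butyldimethylsilyl chloride CC(C)(C)[Si](C)(C)Cl
Why: Silyl ether formation should be selective for the unhindered primary allylic hydroxyl over the secondary one on steric grounds.

**Step 3**
Reactants: 3 (2R,5E)-7-[(tert-butyldimethylsilyl)oxy]-6-methylhept-5-en-2-ol; 4 1-(5-bromo-2-hydroxyphenyl)ethan-1-one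
Product: 5 1-(5-bromo-2-{[(2S,5E)-7-[(tert-butyldimethylsilyl)oxy]-6-methylhept-5-en-2-yl]oxy}phenyl)ethan-1-one
Conditions: PPh3, DIAD, THF, 0 °C to rt
Reagents that add atoms: none
Why: Mitsunobu etherification of the acidic ortho-acyl phenol should proceed by SN2 displacement of the alkoxyphosphonium with inversion, turning the (R)-carbinol into the (S)-aryl ether.

**Step 4**
Reactants: 5 1-(5-bromo-2-{[(2S,5E)-7-[(tert-butyldimethylsilyl)oxy]-6-methylhept-5-en-2-yl]oxy}phenyl)ethan-1-one
Product: 7 1-(5-bromo-2-{[(2S,5E)-7-[(tert-butyldimethylsilyl)oxy]-6-methylhept-5-en-2-yl]oxy}phenyl)-2-diazoethan-1-one, via trifluoroacetyl diketone 6 (not isolated)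
Conditions: LiHMDS, THF, -78 °C; CF3CO2CH2CF3; cold 5% aq HCl work-up; then MsN3, Et3N, H2O, MeCN, rt
Reagents that add atoms: methanesulfonyl azide CS(=O)(=O)N=[N+]=[N-]; 2,2,2-trifluoroethyl trifluoroacetate O=C(OCC(F)(F)F)C(F)(F)F (its trifluoroacetyl group is carried only by intermediate 6)
Why: Detrifluoroacetylative diazo transfer (Claisen trifluoroacetylation of the methyl ketone enolate, then diazo transfer with loss of the trifluoroacetyl group) should give the terminal diazoketone without touching the non-acidic ether stereocentre.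

**Step 5**
Reactants: 7 1-(5-bromo-2-{[(2S,5E)-7-[(tert-butyldimethylsilyl)oxy]-6-methylhept-5-en-2-yl]oxy}phenyl)-2-diazoethan-1-one
Product: 8 (2S)-6-bromo-2-[(3E)-5-[(tert-butyldimethylsilyl)oxy]-4-methylpent-3-en-1-yl]-2-methyl-2,3-dihydro-4H-chromen-4-one
Conditions: Rh2(OAc)4 (1 mol%), CH2Cl2, rt, slow addition of 7 at high dilution
Reagents that add atoms: none
Why: Rh2(OAc)4 should extrude N2 from the diazoketone to give an electrophilic rhodium carbenoid at the future C3, which inserts into the C2–H bond through a concerted three-centre transition state (hydride-like donation of the C–H bond to the carbene carbon with simultaneous C–C bond formation). The closest known reaction type is the dirhodium-carboxylate-catalysed intramolecular C–H insertion of 2-alkoxyaryl α-diazoketones to chroman-4-ones, together with stereoretentive carbenoid insertion into tertiary stereogenic C–H bonds. The pyranone ring closes by C2–C3 bond formation in a six-membered (1,6) insertion mode, the ring atoms being C3, C4, C4a, C8a, O1 and C2. The new quaternary stereocentre C2 is controlled by the existing (S)-methine of the ether: insertion goes with retention, C3 taking the place of H, which gives (S)-C2. The step needs site selectivity for the C2–H bond over the side-chain methyl and methylene C–H bonds, over attack at the ether oxygen (oxonium ylide and 1,2-shift) and over the remote trisubstituted alkene; the C2–H bond is the only tertiary, oxygen-activated C–H bond and the only one in reach of a six-membered transition state because O1 and the acyl group are ortho on the benzene ring, the aryl ether oxygen is a poor and reversibly bound ylide donor with no easy rearrangement exit, and the alkene could only be reached through a nine-membered or larger ring. Slow addition at high dilution should suppress carbene dimerisation.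

**Step 6**
Reactants: 8 (2S)-6-bromo-2-[(3E)-5-[(tert-butyldimethylsilyl)oxy]-4-methylpent-3-en-1-yl]-2-methyl-2,3-dihydro-4H-chromen-4-one
Product: 9 (2S,4RS)-6-bromo-2-[(3E)-5-[(tert-butyldimethylsilyl)oxy]-4-methylpent-3-en-1-yl]-2-methyl-3,4-dihydro-2H-chromen-4-ol
Conditions: NaBH4, MeOH/THF, -20 °C to 0 °C
Reagents that add atoms: none
Why: Borohydride reduction of the aryl ketone should give the C4 carbinol as a mixture of epimers, which does not matter because C4 becomes sp2 in the next step, and the cold, brief conditions avoid retro-oxa-Michael opening of the chromanone, the one pathway that could scramble C2.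

**Step 7**
Reactants: 9 (2S,4RS)-6-bromo-2-[(3E)-5-[(tert-butyldimethylsilyl)oxy]-4-methylpent-3-en-1-yl]-2-methyl-3,4-dihydro-2H-chromen-4-ol
Product: 11 {[(2E)-5-[(2S)-6-bromo-2-methyl-2H-chromen-2-yl]-2-methylpent-2-en-1-yl]oxy}(tert-butyl)dimethylsilane, via chroman-4-yl mesylate 10 (not isolated)
Conditions: MsCl, Et3N (excess), CH2Cl2, 0 °C to 40 °C
Reagents that add atoms: methanesulfonyl chloride CS(=O)(=O)Cl (its mesyl group is carried only by intermediate 10)
Why: Mesylation of the benzylic alcohol and base-mediated elimination (the benzylic position is activated by the ortho ring oxygen) should give the conjugated C3=C4 alkene under non-acidic conditions that spare the allylic silyl ether.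

**Step 8**
Reactants: 12 2,3-dihydroxybenzaldehyde
Product: 13 2,3-bis[(tert-butyldimethylsilyl)oxy]benzaldehyde
Conditions: TBSCl (2.4 equiv), imidazole, DMF, rt
Reagents that add atoms: tert-butyldimethylsilyl chloride CC(C)(C)[Si](C)(C)Cl
Why: Standard silylation of both phenols masks the catechol with groups that leave in the same final operation as the side-chain silyl ether.

**Step 9**
Reactants: 13 2,3-bis[(tert-butyldimethylsilyl)oxy]benzaldehyde
Product: 14 1,2-bis[(tert-butyldimethylsilyl)oxy]-3-ethenylbenzene
Conditions: Ph3PCH3Br, KHMDS, THF, 0 °C to rt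
Reagents that add atoms: methyltriphenylphosphonium bromide C[P+](c1ccccc1)(c1ccccc1)c1ccccc1.[Br-]
Why: Wittig methylenation of the aromatic aldehyde with the non-stabilised ylide should give the styrene under aprotic conditions that keep the aryl silyl ethers.

**Step 10**
Reactants: 14 1,2-bis[(tert-butyldimethylsilyl)oxy]-3-ethenylbenzene; 11 {[(2E)-5-[(2S)-6-bromo-2-methyl-2H-chromen-2-yl]-2-methylpent-2-en-1-yl]oxy}(tert-butyl)dimethylsilane
Product: 16 (2S)-6-{2-[2,3-bis((tert-butyldimethylsilyl)oxy)phenyl]ethyl}-2-[(3E)-5-[(tert-butyldimethylsilyl)oxy]-4-methylpent-3-en-1-yl]-2-methyl-2H-chromene, via B-alkyl-9-BBN borane 15 (not isolated)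
Conditions: 9-BBN (1 equiv to 14), THF, 0 °C to rt; then 11, PdCl2(dppf) (cat.), K3PO4, H2O, THF/DMF, 60 °C
Reagents that add atoms: 9-borabicyclo[3.3.1]nonane B1C2CCCC1CCC2 (its boron and bicycle stay in intermediate 15 only and are not in 16)
Why: Anti-Markovnikov hydroboration of the styrene followed by B-alkyl Suzuki–Miyaura coupling with the aryl bromide should forge the C6–CH2 bond without any hydrogenation, so both alkenes of 11 (which never meet free borane) are preserved, and any aryl silyl ether lost to the aqueous base is harmless because the next step removes all silyl groups.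

**Step 11**
Reactants: 16 (2S)-6-{2-[2,3-bis((tert-butyldimethylsilyl)oxy)phenyl]ethyl}-2-[(3E)-5-[(tert-butyldimethylsilyl)oxy]-4-methylpent-3-en-1-yl]-2-methyl-2H-chromene
Product: 17 3-{2-[(2S)-2-[(3E)-5-hydroxy-4-methylpent-3-en-1-yl]-2-methyl-2H-chromen-6-yl]ethyl}benzene-1,2-diol
Conditions: TBAF, AcOH (1:1), THF, 0 °C to rt, under argon
Reagents that add atoms: none
Why: Fluoride-mediated cleavage of the two aryl and one primary silyl ether, buffered with acetic acid so that the air-sensitive catechol is not exposed as its catecholate, should release the target without touching the chromene or the allylic alcohol.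

**Compound list**
1 | (R)-6-methylhept-5-en-2-ol | C[C@@H](O)CCC=C(C)C | starting material
2 | (2E,6R)-2-methylhept-2-ene-1,6-diol | C[C@@H](O)CC/C=C(\C)CO | intermediate
3 | (2R,5E)-7-[(tert-butyldimethylsilyl)oxy]-6-methylhept-5-en-2-ol | C[C@@H](O)CC/C=C(\C)CO[Si](C)(C)C(C)(C)C | intermediate
4 | 1-(5-bromo-2-hydroxyphenyl)ethan-1-one | CC(=O)c1cc(Br)ccc1O | starting material
5 | 1-(5-bromo-2-{[(2S,5E)-7-[(tert-butyldimethylsilyl)oxy]-6-methylhept-5-en-2-yl]oxy}phenyl)ethan-1-one | C[C@H](Oc1ccc(Br)cc1C(C)=O)CC/C=C(\C)CO[Si](C)(C)C(C)(C)C | intermediate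
6 | 1-(5-bromo-2-{[(2S,5E)-7-[(tert-butyldimethylsilyl)oxy]-6-methylhept-5-en-2-yl]oxy}phenyl)-4,4,4-trifluorobutane-1,3-dione | C[C@H](Oc1ccc(Br)cc1C(=O)CC(=O)C(F)(F)F)CC/C=C(\C)CO[Si](C)(C)C(C)(C)C | intermediate (not isolated)
7 | 1-(5-bromo-2-{[(2S,5E)-7-[(tert-butyldimethylsilyl)oxy]-6-methylhept-5-en-2-yl]oxy}phenyl)-2-diazoethan-1-one | C[C@H](Oc1ccc(Br)cc1C(=O)C=[N+]=[N-])CC/C=C(\C)CO[Si](C)(C)C(C)(C)C | intermediate
8 | (2S)-6-bromo-2-[(3E)-5-[(tert-butyldimethylsilyl)oxy]-4-methylpent-3-en-1-yl]-2-methyl-2,3-dihydro-4H-chromen-4-one | C/C(=C\CC[C@@]1(C)CC(=O)c2cc(Br)ccc2O1)CO[Si](C)(C)C(C)(C)C | intermediate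
9 | (2S,4RS)-6-bromo-2-[(3E)-5-[(tert-butyldimethylsilyl)oxy]-4-methylpent-3-en-1-yl]-2-methyl-3,4-dihydro-2H-chromen-4-ol (both C4 epimers) | C/C(=C\CC[C@@]1(C)CC(O)c2cc(Br)ccc2O1)CO[Si](C)(C)C(C)(C)C | intermediate
10 | (2S,4RS)-6-bromo-2-[(3E)-5-[(tert-butyldimethylsilyl)oxy]-4-methylpent-3-en-1-yl]-2-methyl-3,4-dihydro-2H-chromen-4-yl methanesulfonate | C/C(=C\CC[C@@]1(C)CC(OS(C)(=O)=O)c2cc(Br)ccc2O1)CO[Si](C)(C)C(C)(C)C | intermediate (not isolated)
11 | {[(2E)-5-[(2S)-6-bromo-2-methyl-2H-chromen-2-yl]-2-methylpent-2-en-1-yl]oxy}(tert-butyl)dimethylsilane | C/C(=C\CC[C@@]1(C)C=Cc2cc(Br)ccc2O1)CO[Si](C)(C)C(C)(C)C | intermediate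
12 | 2,3-dihydroxybenzaldehyde | O=Cc1cccc(O)c1O | starting material
13 | 2,3-bis[(tert-butyldimethylsilyl)oxy]benzaldehyde | O=Cc1cccc(O[Si](C)(C)C(C)(C)C)c1O[Si](C)(C)C(C)(C)C | intermediate
14 | 1,2-bis[(tert-butyldimethylsilyl)oxy]-3-ethenylbenzene | C=Cc1cccc(O[Si](C)(C)C(C)(C)C)c1O[Si](C)(C)C(C)(C)C | intermediate
15 | 9-{2-[2,3-bis((tert-butyldimethylsilyl)oxy)phenyl]ethyl}-9-borabicyclo[3.3.1]nonane | CC(C)(C)[Si](C)(C)Oc1cccc(CCB2C3CCCC2CCC3)c1O[Si](C)(C)C(C)(C)C | intermediate (not isolated)
16 | (2S)-6-{2-[2,3-bis((tert-butyldimethylsilyl)oxy)phenyl]ethyl}-2-[(3E)-5-[(tert-butyldimethylsilyl)oxy]-4-methylpent-3-en-1-yl]-2-methyl-2H-chromene | C/C(=C\CC[C@@]1(C)C=Cc2cc(CCc3cccc(O[Si](C)(C)C(C)(C)C)c3O[Si](C)(C)C(C)(C)C)ccc2O1)CO[Si](C)(C)C(C)(C)C | intermediate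
17 | 3-{2-[(2S)-2-[(3E)-5-hydroxy-4-methylpent-3-en-1-yl]-2-methyl-2H-chromen-6-yl]ethyl}benzene-1,2-diol | C/C(=C\CC[C@@]1(C)C=Cc2cc(CCc3cccc(O)c3O)ccc2O1)CO | target

**Step count and risks**
Total steps: 11. Longest linear sequence: 9 steps (steps 1 to 7, 10 and 11); steps 8 and 9 build the catechol arm in parallel.

Steps most likely to fail:

Step 5. The carbenoid may be captured by the aryl ether oxygen and rearrange by 1,2-shift to a benzofuranone, may dimerise, or may insert at a side-chain C–H bond, so that little chromanone forms. The fallback sets out from 3 (with 4) and comes back at 8. Oxidation of 3 with Dess–Martin periodinane should give (5E)-7-[(tert-butyldimethylsilyl)oxy]-6-methylhept-5-en-2-one F1. Kabbe condensation of F1 with 4 (pyrrolidine, EtOH, reflux; aldol condensation, then oxa-Michael closure) should give the racemic chromanone F2. Preparative HPLC on a chiral stationary phase should then separate 8 from its (R)-enantiomer F3, which is discarded.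

Step 3. The redox condensation may stall because the hydrogen-bonded, ortho-acylated phenol is a weak nucleophile toward the hindered alkoxyphosphonium ion, with elimination of the activated alcohol or alkylation of the hydrazide taking over, or inversion may be incomplete. The fallback sets out from 3 and comes back at 5, making the aryl–oxygen bond in place of the alkyl–oxygen bond. Mitsunobu inversion of 3 with the stronger pronucleophile 4-nitrobenzoic acid should give the (S)-4-nitrobenzoate F4. Methanolysis (K2CO3, MeOH) should give the (S)-alcohol F5. The potassium alkoxide of F5 (KHMDS, THF, 0 °C) should then displace fluoride from purchased 1-(5-bromo-2-fluorophenyl)ethan-1-one (CC(=O)c1cc(Br)ccc1F) by SNAr with retention at carbon, giving 5.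

Step 1. The allylic oxidation may stop at low conversion, run on to the enal, or be disturbed by selenium ester formation at the free secondary alcohol. The fallback sets out from 1 and comes back at 2, building the (E)-alkene by olefination. Ozonolysis of 1 (O3, CH2Cl2/MeOH, -78 °C; Me2S) should give (R)-4-hydroxypentanal as its lactol, (5R)-5-methyloxolan-2-ol F6. Wittig reaction of F6 with the purchased stabilised ylide ethyl 2-(triphenylphosphoranylidene)propanoate (toluene, 80 °C; (E)-selective) should give ethyl (2E,6R)-6-hydroxy-2-methylhept-2-enoate F7. DIBAL-H reduction (CH2Cl2, -78 °C) should then give 2.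

**Further compounds**
F1 | step 5 | (5E)-7-[(tert-butyldimethylsilyl)oxy]-6-methylhept-5-en-2-one | CC(=O)CC/C=C(\C)CO[Si](C)(C)C(C)(C)C
F2 | step 5 | racemic 6-bromo-2-[(3E)-5-[(tert-butyldimethylsilyl)oxy]-4-methylpent-3-en-1-yl]-2-methyl-2,3-dihydro-4H-chromen-4-one | C/C(=C\CCC1(C)CC(=O)c2cc(Br)ccc2O1)CO[Si](C)(C)C(C)(C)C
F3 | step 5 | (2R)-6-bromo-2-[(3E)-5-[(tert-butyldimethylsilyl)oxy]-4-methylpent-3-en-1-yl]-2-methyl-2,3-dihydro-4H-chromen-4-one | C/C(=C\CC[C@]1(C)CC(=O)c2cc(Br)ccc2O1)CO[Si](C)(C)C(C)(C)C
F4 | step 3 | (2S,5E)-7-[(tert-butyldimethylsilyl)oxy]-6-methylhept-5-en-2-yl 4-nitrobenzoate | C[C@H](OC(=O)c1ccc(cc1)[N+](=O)[O-])CC/C=C(\C)CO[Si](C)(C)C(C)(C)C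
F5 | step 3 | (2S,5E)-7-[(tert-butyldimethylsilyl)oxy]-6-methylhept-5-en-2-ol | C[C@H](O)CC/C=C(\C)CO[Si](C)(C)C(C)(C)C
F6 | step 1 | (5R)-5-methyloxolan-2-ol (lactol of (R)-4-hydroxypentanal, anomeric mixture) | C[C@@H]1CCC(O)O1
F7 | step 1 | ethyl (2E,6R)-6-hydroxy-2-methylhept-2-enoate | C[C@@H](O)CC/C=C(\C)C(=O)OCC
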